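The free monomer left over is what I read first, as a fraction of its charge, and I work with its logarithm.

| setting | beta | zeta | autumn | spring |
|---|---|---|---|---|
| free monomer | 0.48 M | 0.48 M | 0.48 M | 0.48 M |
| initiator | 24 mM | 96 mM | 48 mM | 48 mM |
| remark | run made earlier | run made earlier |  |  |
| time |  |  | 1.5 h | 0.40 h |

| run | time / min | monomer in chains / % | free monomer / % |
|---|---|---|---|
| beta | 20.0 | 13.4 | 86.5 |
| beta | 40.0 | 24.1 | 73.9 |
| beta | 50.0 | 30.9 | 69.2 |
| beta | 80.0 | 42.9 | 52.4 |
| beta | 90.0 | 47.4 | 51.9 |
| beta | 120 | 56.5 | 40.7 |
| zeta | 8.00 | 14.6 | 84.8 |
| zeta | 20.0 | 38.9 | 59.8 |
| zeta | 40.0 | 62.0 | 34.3 |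
| zeta | 60.0 | 74.5 | 25.5 |
| zeta | 80.0 | 81.5 | 17.6 |
| zeta | 120 | 84.1 | 14.6 |

(each reading ± 1 percentage point)

- the average divides the monomer in chains by the number of chains begun, living and dead together
- the earlier runs do not show the number of chains; that part of a forecast is a guess

1. which of the two ends with the longer chains by the average number of monomer units in a chain (chains begun, living or dead) ("neither" if they lie within 10%) (autumn / spring / neither)
2. average number of monomer units in a chain (chains begun, living or dead) at the end, autumn
3. average number of monomer units in a chain (chains begun, living or dead) at the end, spring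

Autumn and spring each charge 10.0 units of free monomer per initiator, and I call this the units on offer. If every initiator begins one chain, the length (number-average degree of polymerisation) is the units on offer times the fraction of the charge in chains.

So I need that fraction. Beta's leftover of 40.7% after 120 min gives a log slope of 0.00749 /min, and zeta's 34.3% after 40.0 min gives 0.0268 /min. On a log scale 48 mM lies midway between their initiator charges, so I take the log midpoint, 0.0142 /min, a pseudo-first-order line. For autumn's 1.5 h that leaves 28.0%.

The weak link is that straight line, because zeta's last readings, 17.6% and 14.6%, look like a stop. So I measure the leftover above 14.6%. The slopes become 0.00988 /min and 0.0367 /min, with midpoint 0.0190 /min. Autumn then leaves 30.0% and spring 68.7%. Counting the rest as in chains, I commit to 7.00 for autumn and 3.13 for spring.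

The forecast says autumn, with 7 and 2.9, also reckoning that “every initiator starts one chain”. Its spring value is lower than mine.

The flask gives 7.09 for autumn and 3.47 for spring, so autumn is longer.

    free monomer + initiator → living end + monomer in chains (k = 0.150 /M/min)
    free monomer + living end → monomer in chains + living end, rate k2*[living end]*[free monomer] (k = 0.500 /M/min)
    monomer in chains + living end → free monomer + living end, rate k3*[living end] as long as [monomer in chains] is above zero (k = 0.0360 /min)
    living end + free monomer → dead end (k = 0.00900 /M/min)

Autumn is longer because of the difference in time: without it, spring's 3.47 becomes 7.09. My chain count was the second weak link. Spring still holds 22% of its initiator, so the units on offer times its 27.0% in chains, divided by the 78.0% of initiator used, gives 3.47. Autumn, with 2.5% left, gives 7.09.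

A neighbour flask, autumn with 0.29 M of free monomer, offers 6.04 units. With 60.9% in chains and 91.5% of its initiator used, that gives 4.02; the computed length is 4.02.

(The readings were computed on assumed constants; noise was put on by code.)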